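The constants come from no measurement; the result is computed.

At late times target keeps passing on to over-reaction product, so the share asked about is a race between how long target lives and how long the flask runs.

    intermediate B → target (k1 = 0.012 s⁻¹, Ea1 = 95.0 kJ mol⁻¹)
    starting material → intermediate A (k2 = 0.065 s⁻¹, Ea2 = 78.0 kJ mol⁻¹)
    target → over-reaction product (k3 = 0.13 s⁻¹, Ea3 = 83.0 kJ mol⁻¹)
    intermediate A → intermediate B (k4 = 0.36 s⁻¹, Ea4 = 98.0 kJ mol⁻¹)
    solid substrate ⇌ starting material, rate k5*(cs5 - [starting material]) while solid is left; crystals form when [starting material] > cs5 (cs5 = 0.23 mM, k5 = 0.037 s⁻¹)
    starting material + target ⇌ idle adduct, settled at all times (K6 = 820 M⁻¹, ΔH6 = −6.00 kJ mol⁻¹)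
    (constants at 70 °C)

in all of them: solid substrate 2.0 mM; time 50 s
- Saturday's: temperature 120 °C
- Tuesday's: temperature 95 °C
- Monday's: temperature 45 °C
- Wednesday's: temperature 70 °C

- the best flask by share of target in all that became target or over-reaction product; "all alike" if 1.5 percentage points covers them all (Saturday's / Tuesday's / Monday's / Wednesday's / all alike)
- share of target in all that became target or over-reaction product, Saturday's
- share of target in all that became target or over-reaction product, Tuesday's
- share of target in all that became target or over-reaction product, Monday's
- share of target in all that became target or over-reaction product, Wednesday's

- a species is counted by the solid substrate in it: one idle adduct counts as two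
- amounts and yields of target count idle adduct too
- given per volume of solution although it is solid: solid substrate
- the list of constants is for 70 °C, to be carried to other temperatures by the activation energies and enthalpies
- at the start none of the solid substrate is in solution
- what has only dissolved of solid substrate counts as not reacted
- in an amount of target, one idle adduct counts as one target

This reckoning by hand follows Saturday's flask in slow motion. In the first instants nothing is in solution, and solid substrate enters at no more than 0.00851 mM s⁻¹, called r here; the list gives dissolving no activation energy. At 120 °C starting material reacts on with a constant of 2.10 s⁻¹, larger than the dissolving coefficient 0.037 s⁻¹, so in Saturday's flask it stays near 0.00405 mM, far below its solubility. Intermediate B lives 1.21 s, much less than the 50 s allowed, so within seconds Saturday's chain passes on what dissolves.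

In the middle of Saturday's run, target is made at r and lost at k times its free amount, with k = 5.26 s⁻¹. Taking the fast balance as reached, idle adduct holds 0.254 % of the free target, so free target can stand for the whole. The steady state is then r/k.

By the end, over-reaction product has gathered to about r times the time, so r cancels and the share comes to 0.380 %: this is the life ratio w, target's life over the time allowed.

Tuesday's flask gives w = 2.13 %. Wednesday's gives 15.4 %, but there intermediate B lives 83.3 s, longer than the time allowed, so the quick passing-on behind that figure does not hold in Wednesday's flask. In Monday's flask target lives 75.7 s, also longer than the time allowed, so w is no share there. This reckoning names Monday's flask as best and gives no figure for it.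

The forecast also names Monday's, with 0.39 % for Saturday's, 2.75 % for Tuesday's, 88 % for Monday's and 32 % for Wednesday's. Its ground for the hot flasks is that target's loss “leaves only a small steady-state amount against an accumulating over-reaction product”. For Wednesday's it stands above the reckoning's 15.4 %.

The simulation gives Monday's as best, with 0.395 % for Saturday's, 2.77 % for Tuesday's, 88.5 % for Monday's and 31.1 % for Wednesday's.

The forecast held, and Monday's high share is owed mainly to the time allowed: left to 500 s, Monday's flask gives 31.3 % in place of 88.5 %. Saturday's w of 0.380 % stands beside 0.395 %, while Wednesday's 15.4 % lies well under 31.1 %, with 8.07 % still in intermediate B at 50.0 s.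

Saturday's flask repeated at 135 °C takes w, carried by target's activation energy, down to 0.150 %. The run there gives 0.152 %.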